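The vessel was a closed, stirred flask under held gas, and I wanted the target in it at 8.0 d, as a fraction of the charge.

in all of them: gas phase 200 mM (held)
- south-west: substrate 0.40 M; run made earlier
- south-east: substrate 0.60 M; run made earlier
- flask: substrate 0.80 M; time 8.0 d

| run | time / d | target / % | substrate / % |
|---|---|---|---|
| south-west | 1.67 | 69.1 | 4.7 |
| south-west | 3.00 | 60.8 | 0 |
| south-west | 5.00 | 52.2 | 0 |
| south-west | 6.00 | 49.0 | 0.3 |
| south-west | 8.00 | 44.2 | 0 |
| south-west | 10.0 | 39.6 | 0.1 |
| south-east | 0.833 | 62.5 | 27.1 |
| south-east | 1.25 | 69.4 | 11.6 |
| south-east | 2.00 | 68.0 | 3.1 |
| south-east | 4.00 | 55.4 | 0 |
| south-east | 6.00 | 49.1 | 0 |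
| south-east | 10.0 | 39.8 | 0 |

(each reading ± 0.3 percentage points)

- how much target there is at 8.0 d, in percent of the substrate charged
- the change that raises the amount of target at 8.0 d, in percent of the substrate charged most ("none" if none brings more than 2 percentage points) (summer / noon / none)
- amount of target at 8.0 d, in percent of the substrate charged, after noon

- at the start none of the gas is dissolved
- steps thought possible: substrate + dissolved gas -> target; dissolved gas + target -> over-reacted product; gas phase <-> dissolved gas; target <-> isomer of the product; target -> over-reaction product

- summer: doubling the saturation concentration of gas phase, all else as stated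
- noon: doubling the transfer coefficient of the gas phase, all else as stated

In the runs the substrate fell in a roughly pseudo-first-order way, with a half-life read from the south-east run of 0.394 d. That is far shorter than 6.00 d, so by then formation was over and the target was simply being lost. At their different charges the two runs read 49.0 % and 49.1 % at that time, and 39.6 % and 39.8 % at 10.0 d.

I therefore folded the south-west readings and the asked time into one number, 0.106: the loss number, the logarithm of the share of target surviving from 6.00 d to the asked time at a steady rate. It gave me 44.0 % for the flask.

As a test, the south-west run itself read 44.2 % at 8.00 d, which is 0.20 percentage points above that, against a scatter of 0.3 points. So one number nearly served for that run. It could not speak for summer, since both runs held the same saturation. Noon hastens the early uptake of gas, and that stretch ends well before 6.00 d, so I expected little from it. Summer offers more dissolved gas, and once formation is over, the step thought possible that uses dissolved gas is the one from dissolved gas and target to over-reacted product, which consumes target. So I expected no gain from summer either and chose none, as a judgement that neither run tested.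

The forecast gave 44.4 %, none and 44.1 % after noon, holding that “Late loss is therefore first order in target and independent of charge”.

The flask gave 44.5 %, which is 0.50 points above my reckoning, with none as the best change, 44.1 % after noon, and −9.5 points under summer.

    substrate + dissolved gas → target (k = 0.00700 M⁻¹ min⁻¹)
    dissolved gas + target → over-reacted product (k = 1.40 × 10⁻⁴ M⁻¹ min⁻¹)
    gas phase ⇌ dissolved gas, rate k3*(csat - [dissolved gas]) (kL = 0.0120 min⁻¹)
    target ⇌ isomer of the product (K = 0.470, k = 2.20 × 10⁻⁴ min⁻¹)
    target → over-reaction product (k = 2.60 × 10⁻⁵ min⁻¹)

The relaxation half-life of target and isomer of the product, 0.700 d, was short against 8.0 d. Scaled to a reading of the same flask at 5.0 d, the loss number gives 51.7 %, and that flask held 52.4 %.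

Readings and results are simulated with made-up constants; scatter was added.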